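## Structural features

The target contains two rings that are not fused: a cyclopentane (ring A) and a benzene (ring B), joined through the chain ArCH2–CH=C(CH3)–CH2–C(=O)–CH2– that ends on ring A carbon C2. Ring A holds the only two stereocentres, on adjacent carbons: C1 (CH3 and the (E)-4-hydroxy-4-methylpent-2-enoyl group) and C2 (CH3 and the CH2 arm); both are quaternary, both are R, and the two methyl groups are cis. Ring B is a 5-hydroxy-2-methoxy-3-methylphenyl group, a hydroquinone monomethyl ether that is easily oxidised to a quinone. The chain ketone lies β,γ to the E-trisubstituted alkene and can slip into conjugation; it is also 1,5 to the enone carbonyl, so base can trigger an aldol closure, and the enone carries a tertiary allylic alcohol. The real difficulty is the vicinal pair of quaternary stereocentres carrying two different one-carbon branches: a derivative with the same group on both branches (for example the bis-hydroxymethyl compound) would be meso, so the branches must never reach the same oxidation level. The key step exploits the fact that the C1(CH3)(C=O)–C2(CH3)(CH2–) unit of ring A is the C1(CH3)(CO2H)–C2(CH3)2 unit of 1, whose C3 carboxyl, as a carboxamide, lies cis to exactly one of the two C2 methyl groups and can oxidise that methyl before being removed.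

## Logic of the disconnections

38 to 37 (aryl O–Si bond). The phenol is freed last because a free hydroquinone monoether would not survive the preceding oxidation. Nothing is simplified structurally; the forward demand is a desilylation mild enough for the skipped enone and the 1,5-diketone.

37 to 36 (both C=O bonds returned to CH–OH). The two ketones are the fragile functions and are therefore made together and late. The gain is that two carbinol centres need no control; the oxidation must be neutral and must spare the tertiary alcohol and the arene.

36 to 35 to 34 (E-alkene back to alkyne; O–Si bond of the chain carbinol). An alkyne lets a hydroxyl-directed trans-reduction fix the E geometry. The chain silyl ether is removed one step earlier, while the molecule is still an acid-tolerant ynediol; the acid must spare the aryl silyl ether and the hydride must leave the isolated alkene.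

34 to 31 and 32 (bond from carbinol carbon to alkyne carbon; 33 is the nucleophile). This cut detaches the whole five-carbon enone arm as a commodity alkynol and reduces the ring fragment to an aldehyde. The aldehyde sits between two quaternary carbons, so a rod-shaped nucleophile is required.

31 to 30 to 29 (oxidation level of the carbon on C1). Going back to the ester gives a spectator that cannot migrate and never passes through a symmetrical diol pattern, which would open a path to racemisation. The price is the late reduction of a very hindered ester.

29 to 21 and 27 (vinyl C–CH3 and vinyl C–CH2Ar bonds; 28 is the alkenyl metal). Cutting at the alkene separates arene and cyclopentane and sets the E geometry in the bond-forming step. The forward step needs regioselective syn-carbometalation and a coupling that transfers alkenyl and not methyl.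

27 to 26, 25, 23 and 22 (benzylic C–Br, then the aryl–CH2 bond; 24 is the aryl metal). The benzylic carbon is placed ortho to methoxy by directed metalation, which an electrophilic substitution could not do. Ring lithiation must win over the benzylic methyl and over the positions next to the silyloxy group.

21 to 20 to 17 and 18 (O–Si, then the bond from carbinol carbon to propargylic CH2; 19 is the organozinc). The ketone carbon arrives as an aldehyde and the alkyne as a three-carbon unit. The addition must give the propargyl and not the allenyl product.

17 to 15 (the CH2–CHO bond; 16). The oxidised methyl supplies only a one-carbon branch, so one carbon is added. The olefination has to work on a neopentyl aldehyde.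

15 to 14 to 13 (oxidation level, O–Si). These are adjustments only; the alcohol must be freed without letting it close onto the neighbouring ester.

13 to 11 (the C3–CO2H bond, re-attached in the backward sense; 12). The C3 carboxyl is the handle that directs the C–H oxidation and must then vanish. Restoring it recovers the 1,3-dicarboxylic pattern of the chiral pool; the forward step is a radical decarboxylation at a secondary carbon next to a quaternary one.

11 to 8 (acyl C–O bond of the lactone; 9 and 10). Opening the lactone separates the carbon to be deleted from the carbon to be kept. The hydroxy carboxylate must be trapped before it recloses, without touching the ester.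

8 to 4 (the CH2–O bond; 5, 6 and 7). This is the strategic cut: it turns the C2 stereocentre into a geminal dimethyl group, so ring A, both quaternary carbons and the absolute configuration come from a commodity. The forward step must pick one of two methyl groups, which the reach of the cis carboxamide provides. The ester/primary amide pairing of 4 is kept: a free acid would be decarboxylated under the same conditions, and only an N-unsubstituted amide gives an iminolactone that hydrolyses to the lactone. A check of the configuration shows that C1 of 1 becomes the acyl-bearing carbon and the oxidised methyl becomes the CH2 arm on the same face, which is the (1R,2R) arrangement of 38.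

4 to 3 to 2 to 1 (ester C–O, amide C–N, anhydride C–O). The two carboxyl groups are told apart by their steric difference: the nucleophile goes to the carbonyl on the CH carbon, and the tertiary acid is esterified by O-alkylation.

## Other disconnections considered

Alternative 1: The cut removes the two ring-fusion C–CH3 bonds of the bicyclic ketone A2 and leads back to the tetrasubstituted enone A1. The cyclopentanone ring of A2 is temporary: its C2–C3 bond would later be cleaved (enol silylation toward the only enolisable side, then oxidative cleavage) to release the acid on one quaternary carbon and the CH2CHO arm on the other, that is 17 after esterification. In the forward key step a chiral phosphoramidite complex of Cu(O2CC4H3S) would transfer methyl from Me3Al to the β ring-fusion carbon of A1, and the aluminium enolate would be methylated with MeI at the α ring-fusion carbon; the cis ring fusion forces the second methyl onto the face of the first. In its favour, both quaternary centres and both C–CH3 bonds arise in one flask from a catalytic source of chirality, either enantiomer is available, and the ring cleavage delivers the two arms already differentiated with the CH2 arm at its final length, so neither a decarboxylation nor a Wittig homologation is needed. Against it here, an enone substituted at both alkene carbons is a poor acceptor for copper-catalysed conjugate addition, five-membered enones are regarded as harder substrates for enantiocontrol than six-membered ones, and C-methylation of a hindered aluminium enolate to a second quaternary carbon must compete with protonation and O-alkylation. The enantiomeric purity of A2 would have to be measured and perhaps upgraded on a volatile, non-crystalline ketone. In comparison, the alternative is the better plan on step economy (roughly five steps from A1 to 17 against nine from 1). The two are equal in structure from 17 onward, since they share the later route. The chosen plan is safer in mechanism, because its configuration is inherited and the new centre is fixed by intramolecular reach rather than by a catalyst working at the edge of its usual substrate range.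

Alternative 2: The cut removes at once the bond from the acyl carbon to its quaternary carbon and the bond from the CH2 arm to the other quaternary carbon, and traces both to a [2+2] photocycloaddition between the C5=C6 bond of dioxinone A3 (the enantiomer that delivers (1R,2R)-A6) and the tetrasubstituted alkene A4. Irradiation would give cyclobutane A5 with the dioxanone and the cyclopentane cis-fused on opposite faces; acetal opening and retro-aldol cleavage of the cyclobutane (the de Mayo sequence) would give keto ester A6, with an acetyl group on one quaternary carbon and a CH2CO2CH3 arm on the other. In its favour, both quaternary carbons, their cis relationship (guaranteed by the cycloalkene) and both differentiated arms form in one step from two small reagents. The CH2 arm has the right length without homologation, and the acetyl group is already a ketone, so the enone might come from an aldol condensation instead of steps 17 to 22. Against it here, the stereocentres contributed by A3 are destroyed in the fragmentation, so the configuration of A6 depends on two selectivities multiplied: the face of A3 that is attacked and the anti versus syn placement of the cyclopentane. The syn adduct on the same face leads to the enantiomer of A6, and a single remote acetal centre is a modest controller. A tetrasubstituted alkene is also a slow partner, preparative photochemistry limits throughput, and the enolisable methyl ketone (or an enone made from it) would have to be masked before the Me3Al chemistry of step 16. In comparison, the alternative is better on step economy up to the stage of 17 (about three steps from A3 and A4, plus the preparation of A3) and possibly at the enone end. It is the equal of the chosen plan in delivering two distinct arms on a cis-dimethylcyclopentane. The chosen plan is better in stereochemical security, because one selectivity enforced by ring strain replaces two that are not.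

Alternative 3: The cut is made at the vinyl C–CH3 and vinyl C–CH2Ar bonds of the trisubstituted alkene and leads back to the terminal alkyne A7, Me3Al and the benzylic bromide 27; the coupling product is A8. The forward step is the Cp2ZrCl2-catalysed syn-methylalumination of A7 followed by Pd(PPh3)4-catalysed coupling of the alkenylalane with 27. In its favour, the E geometry follows from syn addition and retention, the arene is joined late and convergently, and in A8 the carbon on the acyl-bearing quaternary centre is already at the alcohol oxidation level, so the reduction of a very hindered ester (step 17) is not needed. Against it as the strategy-defining step, it creates no stereocentre and leaves the vicinal quaternary pair of A7 unsolved. A8 also carries a primary neopentyl and a secondary tert-butyldimethylsilyl ether that must later be told apart, and a configurationally pure carbinol is paid for although it becomes a ketone. In comparison, this is not a rival to the chosen plan but the same reaction as step 16, so on the alkene the two are equal in mechanism and selectivity. The alternative is better by one step at the aldehyde stage; the chosen plan is better in protecting-group economy and in supplying the origin of the cyclopentane.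

Key step: step 4

Assumption: the carbinol carbons formed in steps 10 and 19 are carried as epimer mixtures (no configuration is written for them), since both become ketone carbons in step 22; 18 is used as its commercial toluene solution.

## Route

Step 1
Reactants: 1 (1R,3S)-camphoric acid
Product: 2 (1R,5S)-1,8,8-trimethyl-3-oxabicyclo[3.2.1]octane-2,4-dione (camphoric anhydride)
Conditions: Ac2O, reflux
Reagents that add atoms: none
Why: Cyclodehydration of the cis-1,3-diacid to the bridged six-membered anhydride (anhydride formation); no stereocentre is touched.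

Step 2
Reactants: 2 camphoric anhydride
Product: 3 (1R,3S)-3-carbamoyl-1,2,2-trimethylcyclopentane-1-carboxylic acid
Conditions: NH3 (28% aq.), THF, 0 °C to rt; then 2 M HCl to pH 2
Reagents that add atoms: ammonia, SMILES N
Why: Anhydride aminolysis: ammonia attacks the carbonyl on the CH-bearing carbon, which is less shielded than the carbonyl flanked by two fully substituted carbons; the minor regioisomer should be removable by crystallisation.

Step 3
Reactants: 3 amide acid
Product: 4 methyl (1R,3S)-3-carbamoyl-1,2,2-trimethylcyclopentane-1-carboxylate
Conditions: MeI, K2CO3, DMF, rt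
Reagents that add atoms: iodomethane, SMILES CI
Why: SN2 O-alkylation of the carboxylate esterifies the hindered tertiary acid without attack at its carbonyl and leaves the neutral primary amide alone; MeI is used in place of diazomethane for safety.

Step 4
Reactants: 4 methyl (1R,3S)-3-carbamoyl-1,2,2-trimethylcyclopentane-1-carboxylate
Product: 8 methyl (1S,5S,8R)-1,8-dimethyl-4-oxo-3-oxabicyclo[3.3.0]octane-8-carboxylate, via N-iodoamide 5 (not isolated), via iodomethyl amide 6 (not isolated), via iminolactone 7 (not isolated)
Conditions: PhI(OAc)2 (2.5 equiv), I2 (1.2 equiv), ClCH2CH2Cl, visible light (tungsten lamp), 60 °C; then 1 M HCl, THF, rt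
Reagents that add atoms: water, SMILES O
Why: AcOI formed from PhI(OAc)2 and I2 N-iodinates the amide to 5; light cleaves the N–I bond, the amidyl radical takes a hydrogen atom from the geminal methyl on its own face through a six-membered transition state (N, C=O, C3, C2, CH3, H), and the primary radical is iodinated to 6. The amide oxygen then displaces iodide at the CH2 in a 5-exo-tet closure to iminolactone 7, which aqueous acid hydrolyses to 8. The closest known reaction type is the photolysis of N-iodoamides to γ-lactones (a Hofmann–Löffler–Freytag-type radical relay), known for an angular methyl on a quaternary carbon cis-vicinal to a ring carboxamide. The new stereocentre (C1 of 8, the former CMe2 carbon) is set by the substrate: only the methyl cis to the C3 carboxamide gives an iodide that can close a cis-fused bicyclo[3.3.0] lactone. The step needs site selectivity over the trans methyl, the ring CH2 groups and the C1 methyl; the trans methyl would need a more strained trans-fused array and could not lactonise, C5–H needs a bridged transition state, and the C1 methyl needs a seven-membered one on the far face. O- rather than N-alkylation is expected for a neutral primary amide.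

Step 5
Reactants: 8 lactone ester
Product: 11 (1S,2S,3R)-2-{[tert-butyl(dimethyl)silyl]oxymethyl}-3-(methoxycarbonyl)-2,3-dimethylcyclopentane-1-carboxylic acid, via potassium hydroxy carboxylate 9 (not isolated), via bis-silyl derivative 10 (not isolated)
Conditions: KOH (1.1 equiv), MeOH/H2O, rt; evaporate; TBSCl (3 equiv), imidazole, DMF, rt; then K2CO3, MeOH/THF/H2O, rt; aq. KHSO4 to pH 4
Reagents that add atoms: potassium hydroxide, SMILES [K+].[OH-]; tert-butyl(chloro)dimethylsilane, SMILES CC(C)(C)[Si](C)(C)Cl
Why: Hydroxide opens the γ-lactone while the ester between two quaternary carbons resists saponification; salt 9 is silylated on both oxygens before it can relactonise, and carbonate cleaves only the labile silyl ester of 10 (saponification, silyl protection).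

Step 6
Reactants: 11 silyloxy acid
Product: 13 methyl (1R,2S)-2-{[tert-butyl(dimethyl)silyl]oxymethyl}-1,2-dimethylcyclopentane-1-carboxylate, via thiohydroxamate ester 12 (not isolated)
Conditions: N-hydroxypyridine-2-thione, DCC, DMAP (cat.), CH2Cl2, dark, rt; then t-BuSH, visible light, rt
Reagents that add atoms: none
Why: Barton reductive decarboxylation: ester 12 fragments under light to the secondary C3 radical, which takes hydrogen from the thiol; the C3 stereocentre is deleted, and the thiol replaces tin hydride.

Step 7
Reactants: 13 silyl ether ester
Product: 14 methyl (1R,2S)-2-(hydroxymethyl)-1,2-dimethylcyclopentane-1-carboxylate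
Conditions: n-Bu4NF, AcOH (1:1), THF, 0 °C to rt
Reagents that add atoms: none
Why: Fluoride cleaves the Si–O bond; the acetic acid buffer keeps the alkoxide from forming, because the cis CH2O/CO2Me pair could close a γ-lactone, and the alcohol is oxidised at once.

Step 8
Reactants: 14 hydroxy ester
Product: 15 methyl (1R,2S)-2-formyl-1,2-dimethylcyclopentane-1-carboxylate
Conditions: Dess–Martin periodinane, pyridine, CH2Cl2, 0 °C
Reagents that add atoms: none
Why: Dess–Martin oxidation of a neopentyl primary alcohol under buffered, non-aqueous conditions; the aldehyde has no α-hydrogen and cannot epimerise.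

Step 9
Reactants: 15 aldehyde ester
Product: 17 methyl (1R,2R)-1,2-dimethyl-2-(2-oxoethyl)cyclopentane-1-carboxylate, via enol ether 16 (not isolated)
Conditions: Ph3P(CH2OMe)Cl, KN(SiMe3)2, THF, 0 °C to rt; then 2 M aq. HCl (cat.), THF, rt
Reagents that add atoms: (methoxymethyl)triphenylphosphonium chloride, SMILES COC[P+](c1ccccc1)(c1ccccc1)c1ccccc1.[Cl-]; water, SMILES O
Why: Wittig reaction with the small, reactive methoxymethylene ylide tolerates the neopentyl aldehyde, and acid hydrolysis of enol ether 16 gives the one-carbon homologue; the hindered ester is untouched.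

Step 10
Reactants: 17 homologated aldehyde; 18 3-bromoprop-1-yne
Product: 20 methyl (1R,2R)-2-(2-hydroxypent-4-yn-1-yl)-1,2-dimethylcyclopentane-1-carboxylate (both carbinol epimers), via allenylzinc bromide 19 (not isolated)
Conditions: Zn dust, 18 (80% in toluene), THF, 0 °C; then 17, −78 to 0 °C; aq. NH4Cl
Reagents that add atoms: none
Why: Barbier-type propargylation: allenylzinc bromide 19 adds to the aldehyde through a six-membered SE2′ transition state to give the homopropargylic alcohol; the carbinol centre is uncontrolled and is oxidised later.

Step 11
Reactants: 20 homopropargylic alcohol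
Product: 21 methyl (1R,2R)-2-(2-{[tert-butyl(dimethyl)silyl]oxy}pent-4-yn-1-yl)-1,2-dimethylcyclopentane-1-carboxylate
Conditions: TBSCl, imidazole, DMF, rt
Reagents that add atoms: tert-butyl(chloro)dimethylsilane, SMILES CC(C)(C)[Si](C)(C)Cl
Why: Standard silylation of a secondary alcohol; it masks the carbinol during the carboalumination and the later oxidation of the primary alcohol, and prevents δ-lactonisation.

Step 12
Reactants: 22 4-methoxy-3-methylphenol
Product: 23 (4-methoxy-3-methylphenoxy)tri(propan-2-yl)silane
Conditions: TIPSCl, imidazole, DMF, rt
Reagents that add atoms: chlorotri(propan-2-yl)silane, SMILES CC(C)[Si](Cl)(C(C)C)C(C)C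
Why: Phenol silylation; the bulky triisopropylsilyl group survives organolithium, aluminium and hydride reagents and shields its own ortho positions from metalation.

Step 13
Reactants: 23 aryl silyl ether
Product: 25 2-methoxy-3-methyl-5-{[tri(propan-2-yl)silyl]oxy}benzaldehyde, via aryllithium 24 (not isolated)
Conditions: n-BuLi, TMEDA, Et2O, 0 °C to rt; then DMF, 0 °C; aq. NH4Cl
Reagents that add atoms: N,N-dimethylformamide, SMILES CN(C)C=O
Why: Directed ortho-metalation: methoxy directs lithiation to its only free ortho position to give 24, while the silyloxy group is a poor director and blocks its neighbours; formylation with DMF follows.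

Step 14
Reactants: 25 aryl aldehyde
Product: 26 (2-methoxy-3-methyl-5-{[tri(propan-2-yl)silyl]oxy}phenyl)methanol
Conditions: NaBH4, MeOH, 0 °C
Reagents that add atoms: none
Why: Borohydride reduction of an aryl aldehyde; the silyl ether is inert.

Step 15
Reactants: 26 benzylic alcohol
Product: 27 [3-(bromomethyl)-4-methoxy-5-methylphenoxy]tri(propan-2-yl)silane
Conditions: CBr4, PPh3, CH2Cl2, 0 °C
Reagents that add atoms: tetrabromomethane, SMILES BrC(Br)(Br)Br
Why: Appel bromination under neutral conditions, compatible with the aryl silyl ether; the electron-rich benzylic bromide is used fresh.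

Step 16
Reactants: 21 silyl-protected alkyne; 27 benzylic bromide
Product: 29 methyl (1R,2R)-2-[(4E)-2-(tert-butyldimethylsilyloxy)-6-[2-methoxy-3-methyl-5-(triisopropylsilyloxy)phenyl]-4-methylhex-4-en-1-yl]-1,2-dimethylcyclopentane-1-carboxylate, via alkenylalane 28 (not isolated)
Conditions: Me3Al (3 equiv), Cp2ZrCl2 (0.3 equiv), CH2Cl2, 0 °C to rt; volatiles removed; then 27, Pd(PPh3)4 (5 mol%), THF, rt
Reagents that add atoms: trimethylaluminium, SMILES C[Al](C)C
Why: Negishi methylalumination–cross-coupling: Cp2ZrCl2-catalysed syn-carboalumination puts methyl on the internal and aluminium on the terminal alkyne carbon to give (E)-alkenylalane 28, and Pd(PPh3)4-catalysed coupling with the benzylic bromide proceeds with retention, fixing the E-trisubstituted alkene; the hindered ester and the silyl ethers tolerate Me3Al at room temperature.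

Step 17
Reactants: 29 coupled ester
Product: 30 [(1R,2R)-2-[(4E)-2-(tert-butyldimethylsilyloxy)-6-[2-methoxy-3-methyl-5-(triisopropylsilyloxy)phenyl]-4-methylhex-4-en-1-yl]-1,2-dimethylcyclopentyl]methanol
Conditions: i-Bu2AlH (3 equiv), CH2Cl2, −78 to 0 °C; then H2O
Reagents that add atoms: none
Why: Ester reduction: excess i-Bu2AlH takes the ester to the primary alcohol; the hindered position only slows the reaction, and the silyl ethers and the alkene are inert.

Step 18
Reactants: 30 primary alcohol
Product: 31 (1R,2R)-2-[(4E)-2-(tert-butyldimethylsilyloxy)-6-[2-methoxy-3-methyl-5-(triisopropylsilyloxy)phenyl]-4-methylhex-4-en-1-yl]-1,2-dimethylcyclopentane-1-carbaldehyde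
Conditions: Dess–Martin periodinane, pyridine, CH2Cl2, 0 °C to rt
Reagents that add atoms: none
Why: Dess–Martin oxidation to a neopentyl aldehyde that has no α-hydrogen; the silyl ethers and the alkene are unaffected.

Step 19
Reactants: 31 aldehyde; 32 2-methylbut-3-yn-2-ol
Product: 34 1-[(1R,2R)-2-[(4E)-2-(tert-butyldimethylsilyloxy)-6-[2-methoxy-3-methyl-5-(triisopropylsilyloxy)phenyl]-4-methylhex-4-en-1-yl]-1,2-dimethylcyclopentyl]-4-methylpent-2-yne-1,4-diol (both carbinol epimers), via dilithiated alkynol 33 (not isolated)
Conditions: 32 (4 equiv), n-BuLi (8 equiv), THF, −78 to 0 °C; then 31, −78 °C to rt; aq. NH4Cl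
Reagents that add atoms: none
Why: Acetylide 1,2-addition: the dilithio species 33 is a slim nucleophile that can reach the hindered aldehyde; the carbinol centre forms as an epimer mixture and is oxidised in step 22.

Step 20
Reactants: 34 silyl-protected ynediol
Product: 35 1-[(1R,2R)-2-[(4E)-2-hydroxy-6-[2-methoxy-3-methyl-5-(triisopropylsilyloxy)phenyl]-4-methylhex-4-en-1-yl]-1,2-dimethylcyclopentyl]-4-methylpent-2-yne-1,4-diol
Conditions: camphor-10-sulfonic acid (cat.), MeOH, rt
Reagents that add atoms: none
Why: Acid-catalysed methanolysis removes the alkyl silyl ether but not the aryl triisopropylsilyl ether; it is done at the ynediol stage, which tolerates acid better than the later allylic diol.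

Step 21
Reactants: 35 ynetriol
Product: 36 (2E)-1-[(1R,2R)-2-[(4E)-2-hydroxy-6-[2-methoxy-3-methyl-5-(triisopropylsilyloxy)phenyl]-4-methylhex-4-en-1-yl]-1,2-dimethylcyclopentyl]-4-methylpent-2-ene-1,4-diol
Conditions: NaAlH2(OCH2CH2OMe)2 (5 equiv), THF, 0 °C to rt; then H2O
Reagents that add atoms: none
Why: Propargylic alcohol reduction: alkoxide-directed trans-hydroalumination and protonolysis give the E-alkene from either flanking alkoxide; the isolated trisubstituted alkene is not reduced.

Step 22
Reactants: 36 enetriol
Product: 37 (2E)-4-hydroxy-1-[(1R,2R)-2-[(4E)-6-[2-methoxy-3-methyl-5-(triisopropylsilyloxy)phenyl]-4-methyl-2-oxohex-4-en-1-yl]-1,2-dimethylcyclopentyl]-4-methylpent-2-en-1-one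
Conditions: Dess–Martin periodinane (3 equiv), pyridine, CH2Cl2, 0 °C
Reagents that add atoms: none
Why: Both secondary carbinols are oxidised in one buffered Dess–Martin oxidation, the tertiary alcohol cannot react, and the neutral conditions keep the β,γ-unsaturated ketone out of conjugation; the phenol stays silylated because a free p-methoxyphenol would be oxidised.

Step 23
Reactants: 37 silylated diketone
Product: 38 (2E)-4-hydroxy-1-[(1R,2R)-2-[(4E)-6-(5-hydroxy-2-methoxy-3-methylphenyl)-4-methyl-2-oxohex-4-en-1-yl]-1,2-dimethylcyclopentyl]-4-methylpent-2-en-1-one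
Conditions: n-Bu4NF, AcOH (1:1), THF, 0 °C
Reagents that add atoms: none
Why: Fluoride cleaves the aryl silyl ether rapidly; the acetic acid buffer suppresses base-promoted alkene migration and aldol closure of the 1,5-diketone.

## Compound list

1 | (1R,3S)-camphoric acid | CC1(C)[C@@H](C(=O)O)CC[C@@]1(C)C(=O)O | starting material
2 | (1R,5S)-1,8,8-trimethyl-3-oxabicyclo[3.2.1]octane-2,4-dione | CC1(C)[C@@H]2CC[C@@]1(C)C(=O)OC2=O | intermediate
3 | (1R,3S)-3-carbamoyl-1,2,2-trimethylcyclopentane-1-carboxylic acid | CC1(C)[C@@H](C(N)=O)CC[C@@]1(C)C(=O)O | intermediate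
4 | methyl (1R,3S)-3-carbamoyl-1,2,2-trimethylcyclopentane-1-carboxylate | COC(=O)[C@]1(C)CC[C@H](C(N)=O)C1(C)C | intermediate
5 | methyl (1R,3S)-3-(iodocarbamoyl)-1,2,2-trimethylcyclopentane-1-carboxylate | COC(=O)[C@]1(C)CC[C@H](C(=O)NI)C1(C)C | intermediate
6 | methyl (1R,2S,3S)-3-carbamoyl-2-(iodomethyl)-1,2-dimethylcyclopentane-1-carboxylate (iodomethyl cis to carbamoyl) | COC(=O)[C@]1(C)CC[C@H](C(N)=O)[C@]1(C)CI | intermediate
7 | methyl (1S,5S,8R)-4-imino-1,8-dimethyl-3-oxabicyclo[3.3.0]octane-8-carboxylate | COC(=O)[C@]1(C)CC[C@@H]2C(=N)OC[C@]12C | intermediate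
8 | methyl (1S,5S,8R)-1,8-dimethyl-4-oxo-3-oxabicyclo[3.3.0]octane-8-carboxylate (cis-fused) | COC(=O)[C@]1(C)CC[C@@H]2C(=O)OC[C@]12C | intermediate
9 | potassium (1S,2S,3R)-2-(hydroxymethyl)-3-(methoxycarbonyl)-2,3-dimethylcyclopentane-1-carboxylate | COC(=O)[C@]1(C)CC[C@H](C(=O)[O-])[C@]1(C)CO.[K+] | intermediate
10 | tert-butyl(dimethyl)silyl ester of acid 11 | COC(=O)[C@]1(C)CC[C@H](C(=O)O[Si](C)(C)C(C)(C)C)[C@]1(C)CO[Si](C)(C)C(C)(C)C | intermediate
11 | (1S,2S,3R)-2-{[tert-butyl(dimethyl)silyl]oxymethyl}-3-(methoxycarbonyl)-2,3-dimethylcyclopentane-1-carboxylic acid | COC(=O)[C@]1(C)CC[C@H](C(=O)O)[C@]1(C)CO[Si](C)(C)C(C)(C)C | intermediate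
12 | 2-thioxopyridin-1(2H)-yl ester of acid 11 (O-acyl thiohydroxamate) | COC(=O)[C@]1(C)CC[C@H](C(=O)ON2C=CC=CC2=S)[C@]1(C)CO[Si](C)(C)C(C)(C)C | intermediate
13 | methyl (1R,2S)-2-{[tert-butyl(dimethyl)silyl]oxymethyl}-1,2-dimethylcyclopentane-1-carboxylate | COC(=O)[C@]1(C)CCC[C@]1(C)CO[Si](C)(C)C(C)(C)C | intermediate
14 | methyl (1R,2S)-2-(hydroxymethyl)-1,2-dimethylcyclopentane-1-carboxylate | COC(=O)[C@]1(C)CCC[C@]1(C)CO | intermediate
15 | methyl (1R,2S)-2-formyl-1,2-dimethylcyclopentane-1-carboxylate | COC(=O)[C@]1(C)CCC[C@]1(C)C=O | intermediate
16 | methyl (1R,2R)-2-(2-methoxyethenyl)-1,2-dimethylcyclopentane-1-carboxylate (E/Z mixture) | COC(=O)[C@]1(C)CCC[C@]1(C)C=COC | intermediate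
17 | methyl (1R,2R)-1,2-dimethyl-2-(2-oxoethyl)cyclopentane-1-carboxylate | COC(=O)[C@]1(C)CCC[C@]1(C)CC=O | intermediate
18 | 3-bromoprop-1-yne | C#CCBr | starting material
19 | bromo(propa-1,2-dien-1-yl)zinc | C=C=C[Zn]Br | intermediate
20 | methyl (1R,2R)-2-(2-hydroxypent-4-yn-1-yl)-1,2-dimethylcyclopentane-1-carboxylate (carbinol epimers) | COC(=O)[C@]1(C)CCC[C@]1(C)CC(O)CC#C | intermediate
21 | methyl (1R,2R)-2-(2-{[tert-butyl(dimethyl)silyl]oxy}pent-4-yn-1-yl)-1,2-dimethylcyclopentane-1-carboxylate (carbinol epimers) | COC(=O)[C@]1(C)CCC[C@]1(C)CC(CC#C)O[Si](C)(C)C(C)(C)C | intermediate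
22 | 4-methoxy-3-methylphenol | COc1ccc(O)cc1C | starting material
23 | (4-methoxy-3-methylphenoxy)tri(propan-2-yl)silane | COc1ccc(O[Si](C(C)C)(C(C)C)C(C)C)cc1C | intermediate
24 | [2-methoxy-3-methyl-5-(triisopropylsilyloxy)phenyl]lithium | COc1c([Li])cc(O[Si](C(C)C)(C(C)C)C(C)C)cc1C | intermediate
25 | 2-methoxy-3-methyl-5-{[tri(propan-2-yl)silyl]oxy}benzaldehyde | COc1c(C)cc(O[Si](C(C)C)(C(C)C)C(C)C)cc1C=O | intermediate
26 | (2-methoxy-3-methyl-5-{[tri(propan-2-yl)silyl]oxy}phenyl)methanol | COc1c(C)cc(O[Si](C(C)C)(C(C)C)C(C)C)cc1CO | intermediate
27 | [3-(bromomethyl)-4-methoxy-5-methylphenoxy]tri(propan-2-yl)silane | COc1c(C)cc(O[Si](C(C)C)(C(C)C)C(C)C)cc1CBr | intermediate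
28 | methyl (1R,2R)-2-[(4E)-2-(tert-butyldimethylsilyloxy)-5-(dimethylalumanyl)-4-methylpent-4-en-1-yl]-1,2-dimethylcyclopentane-1-carboxylate | COC(=O)[C@]1(C)CCC[C@]1(C)CC(O[Si](C)(C)C(C)(C)C)C/C(C)=C/[Al](C)C | intermediate
29 | methyl (1R,2R)-2-[(4E)-2-(tert-butyldimethylsilyloxy)-6-[2-methoxy-3-methyl-5-(triisopropylsilyloxy)phenyl]-4-methylhex-4-en-1-yl]-1,2-dimethylcyclopentane-1-carboxylate | COc1c(C)cc(O[Si](C(C)C)(C(C)C)C(C)C)cc1C/C=C(\C)CC(O[Si](C)(C)C(C)(C)C)C[C@@]1(C)CCC[C@@]1(C)C(=O)OC | intermediate
30 | [(1R,2R)-2-[(4E)-2-(tert-butyldimethylsilyloxy)-6-[2-methoxy-3-methyl-5-(triisopropylsilyloxy)phenyl]-4-methylhex-4-en-1-yl]-1,2-dimethylcyclopentyl]methanol | COc1c(C)cc(O[Si](C(C)C)(C(C)C)C(C)C)cc1C/C=C(\C)CC(O[Si](C)(C)C(C)(C)C)C[C@@]1(C)CCC[C@@]1(C)CO | intermediate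
31 | (1R,2R)-2-[(4E)-2-(tert-butyldimethylsilyloxy)-6-[2-methoxy-3-methyl-5-(triisopropylsilyloxy)phenyl]-4-methylhex-4-en-1-yl]-1,2-dimethylcyclopentane-1-carbaldehyde | COc1c(C)cc(O[Si](C(C)C)(C(C)C)C(C)C)cc1C/C=C(\C)CC(O[Si](C)(C)C(C)(C)C)C[C@@]1(C)CCC[C@@]1(C)C=O | intermediate
32 | 2-methylbut-3-yn-2-ol | CC(C)(O)C#C | starting material
33 | O,C-dilithio-2-methylbut-3-yn-2-ol | [Li]OC(C)(C)C#C[Li] | intermediate
34 | 1-[(1R,2R)-2-[(4E)-2-(tert-butyldimethylsilyloxy)-6-[2-methoxy-3-methyl-5-(triisopropylsilyloxy)phenyl]-4-methylhex-4-en-1-yl]-1,2-dimethylcyclopentyl]-4-methylpent-2-yne-1,4-diol | COc1c(C)cc(O[Si](C(C)C)(C(C)C)C(C)C)cc1C/C=C(\C)CC(O[Si](C)(C)C(C)(C)C)C[C@@]1(C)CCC[C@@]1(C)C(O)C#CC(C)(C)O | intermediate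
35 | 1-[(1R,2R)-2-[(4E)-2-hydroxy-6-[2-methoxy-3-methyl-5-(triisopropylsilyloxy)phenyl]-4-methylhex-4-en-1-yl]-1,2-dimethylcyclopentyl]-4-methylpent-2-yne-1,4-diol | COc1c(C)cc(O[Si](C(C)C)(C(C)C)C(C)C)cc1C/C=C(\C)CC(O)C[C@@]1(C)CCC[C@@]1(C)C(O)C#CC(C)(C)O | intermediate
36 | (2E)-1-[(1R,2R)-2-[(4E)-2-hydroxy-6-[2-methoxy-3-methyl-5-(triisopropylsilyloxy)phenyl]-4-methylhex-4-en-1-yl]-1,2-dimethylcyclopentyl]-4-methylpent-2-ene-1,4-diol | COc1c(C)cc(O[Si](C(C)C)(C(C)C)C(C)C)cc1C/C=C(\C)CC(O)C[C@@]1(C)CCC[C@@]1(C)C(O)/C=C/C(C)(C)O | intermediate
37 | (2E)-4-hydroxy-1-[(1R,2R)-2-[(4E)-6-[2-methoxy-3-methyl-5-(triisopropylsilyloxy)phenyl]-4-methyl-2-oxohex-4-en-1-yl]-1,2-dimethylcyclopentyl]-4-methylpent-2-en-1-one | COc1c(C)cc(O[Si](C(C)C)(C(C)C)C(C)C)cc1C/C=C(\C)CC(=O)C[C@@]1(C)CCC[C@@]1(C)C(=O)/C=C/C(C)(C)O | intermediate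
38 | (2E)-4-hydroxy-1-[(1R,2R)-2-[(4E)-6-(5-hydroxy-2-methoxy-3-methylphenyl)-4-methyl-2-oxohex-4-en-1-yl]-1,2-dimethylcyclopentyl]-4-methylpent-2-en-1-one | COc1c(C)cc(O)cc1C/C=C(\C)CC(=O)C[C@@]1(C)CCC[C@@]1(C)C(=O)/C=C/C(C)(C)O | target

## Step count and least certain steps

Total: 23 steps. Longest linear sequence: 19 steps (steps 1 to 11 and 16 to 23, from 1 to 38); the arene branch (steps 12 to 15) has 4 steps.

Step 4 (key step). The most likely failure is hydrogen abstraction at a site other than the cis methyl (the trans methyl or ring C5–H), which would consume material as iodides that cannot lactonise. Next most likely is interception of the primary amide by the trivalent iodine reagent (Hofmann-type rearrangement) or N-closure to a lactam, because the amide is an ambident nucleophile. The fallback sets out from 1 and returns to the route at 8, using an alkoxy radical in place of the amidyl radical. Double O-methylation of 1 (MeI, K2CO3, DMF) would give dimethyl (1R,3S)-1,2,2-trimethylcyclopentane-1,3-dicarboxylate F1. LiBH4 in THF should reduce only the ester on the CH-bearing carbon and give methyl (1R,3S)-3-(hydroxymethyl)-1,2,2-trimethylcyclopentane-1-carboxylate F2. The alkoxy radical generated from F2 with PhI(OAc)2 and I2 under visible light should abstract hydrogen from the same cis methyl through a six-membered transition state and close the cyclic ether methyl (1S,5S,8R)-1,8-dimethyl-3-oxabicyclo[3.3.0]octane-8-carboxylate F3. Oxidation of F3 with RuCl3 (cat.) and NaIO4 at the less hindered OCH2, the one next to the CH carbon, would give 8.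

Step 5. The hydroxy carboxylate may reclose to 8 during drying or silylation, or on acidification, because the cis γ-hydroxy acid lactonises very readily; incomplete differentiation of silyl ester and silyl ether is the second concern. The fallback sets out from 8 and returns at 14; it removes the lactone carbonyl by radical fragmentation and never forms the hydroxy acid. Reduction of 8 with i-Bu2AlH (1.1 equiv, −78 °C) should stop at the lactol methyl (1S,5S,8R)-4-hydroxy-1,8-dimethyl-3-oxabicyclo[3.3.0]octane-8-carboxylate F4, since the hindered ester reacts far more slowly. The alkoxy radical of F4 (PhI(OAc)2, I2, visible light) should undergo β-scission of the C–C bond to C3 and iodine trapping to give methyl 2-[(formyloxy)methyl]-3-iodo-1,2-dimethylcyclopentane-1-carboxylate F5 (C3 epimers). Hydrogenolysis (H2, palladium on carbon, Et3N) would give methyl (1R,2S)-2-[(formyloxy)methyl]-1,2-dimethylcyclopentane-1-carboxylate F6, and mild methanolysis of the formate (KHCO3, MeOH) would give 14.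

Step 7. The freed hydroxyl may close onto the neighbouring ester (γ-lactonisation), helped by the two quaternary carbons, which would merge the two branches into one ring and stall the route. The fallback sets out from 8 and returns at 15 without ever freeing the alcohol. Step 5 run with Et3SiCl in place of TBSCl would give (1S,2S,3R)-3-(methoxycarbonyl)-2,3-dimethyl-2-[(triethylsilyloxy)methyl]cyclopentane-1-carboxylic acid F7. Barton decarboxylation as in step 6 would give methyl (1R,2S)-1,2-dimethyl-2-[(triethylsilyloxy)methyl]cyclopentane-1-carboxylate F8. Swern conditions ((COCl)2, DMSO, Et3N, CH2Cl2, −78 °C to rt), which convert primary triethylsilyl ethers directly into aldehydes, would then give 15.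

Step 16. Carbometalation may be incomplete, or methyl rather than alkenyl may be transferred from aluminium to the benzylpalladium intermediate, because excess Me3Al is present and the alane carries a bulky neighbour; homocoupling of the reactive benzylic bromide is also possible. The fallback sets out from 21 and 27 and returns at 29, with the polarity of the coupling reversed. Carboalumination of 21 as before and quenching with I2 would give the isolable vinyl iodide methyl (1R,2R)-2-[(4E)-2-(tert-butyldimethylsilyloxy)-5-iodo-4-methylpent-4-en-1-yl]-1,2-dimethylcyclopentane-1-carboxylate F9. Zinc insertion into 27 (Zn dust, THF) would give the benzylzinc bromide [2-methoxy-3-methyl-5-(triisopropylsilyloxy)benzyl]zinc bromide F10. Negishi coupling of F9 with F10 under Pd(PPh3)4 catalysis would give 29.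

Step 23. Fluoride is basic enough to move the skipped double bond into conjugation with the ketone or to start an aldol closure of the 1,5-diketone, both driven by the acidity of the doubly activated CH2 between alkene and ketone. The fallback sets out from 36 and returns at 38; the phenol is unmasked before the sensitive ketones exist and is carried as an acetate that is removed without base. Desilylation of 36 (n-Bu4NF, THF) would give (2E)-1-[(1R,2R)-2-[(4E)-2-hydroxy-6-(5-hydroxy-2-methoxy-3-methylphenyl)-4-methylhex-4-en-1-yl]-1,2-dimethylcyclopentyl]-4-methylpent-2-ene-1,4-diol F11. Phenoxide-selective acetylation (Ac2O, K2CO3, acetone) would give its aryl acetate F12, and Dess–Martin oxidation as in step 22 would give the diketone aryl acetate F13. Cleavage of the aryl acetate with NH4OAc in aqueous MeOH at rt, a neutral method selective for phenolic acetates, would give 38.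

## Further compounds

F1 | step 4 | dimethyl (1R,3S)-1,2,2-trimethylcyclopentane-1,3-dicarboxylate | COC(=O)[C@]1(C)CC[C@H](C(=O)OC)C1(C)C
F2 | step 4 | methyl (1R,3S)-3-(hydroxymethyl)-1,2,2-trimethylcyclopentane-1-carboxylate | COC(=O)[C@]1(C)CC[C@H](CO)C1(C)C
F3 | step 4 | methyl (1S,5S,8R)-1,8-dimethyl-3-oxabicyclo[3.3.0]octane-8-carboxylate | COC(=O)[C@]1(C)CC[C@@H]2COC[C@]12C
F4 | step 5 | methyl (1S,5S,8R)-4-hydroxy-1,8-dimethyl-3-oxabicyclo[3.3.0]octane-8-carboxylate (anomer mixture) | COC(=O)[C@]1(C)CC[C@@H]2C(O)OC[C@]12C
F5 | step 5 | methyl 2-[(formyloxy)methyl]-3-iodo-1,2-dimethylcyclopentane-1-carboxylate (ring configuration as in 13, C3 epimers) | COC(=O)[C@]1(C)CCC(I)[C@]1(C)COC=O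
F6 | step 5 | methyl (1R,2S)-2-[(formyloxy)methyl]-1,2-dimethylcyclopentane-1-carboxylate | COC(=O)[C@]1(C)CCC[C@]1(C)COC=O
F7 | step 7 | (1S,2S,3R)-3-(methoxycarbonyl)-2,3-dimethyl-2-[(triethylsilyloxy)methyl]cyclopentane-1-carboxylic acid | COC(=O)[C@]1(C)CC[C@H](C(=O)O)[C@]1(C)CO[Si](CC)(CC)CC
F8 | step 7 | methyl (1R,2S)-1,2-dimethyl-2-[(triethylsilyloxy)methyl]cyclopentane-1-carboxylate | COC(=O)[C@]1(C)CCC[C@]1(C)CO[Si](CC)(CC)CC
F9 | step 16 | methyl (1R,2R)-2-[(4E)-2-(tert-butyldimethylsilyloxy)-5-iodo-4-methylpent-4-en-1-yl]-1,2-dimethylcyclopentane-1-carboxylate | COC(=O)[C@]1(C)CCC[C@]1(C)CC(O[Si](C)(C)C(C)(C)C)C/C(C)=C/I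
F10 | step 16 | [2-methoxy-3-methyl-5-(triisopropylsilyloxy)benzyl]zinc bromide | COc1c(C)cc(O[Si](C(C)C)(C(C)C)C(C)C)cc1C[Zn]Br
F11 | step 23 | (2E)-1-[(1R,2R)-2-[(4E)-2-hydroxy-6-(5-hydroxy-2-methoxy-3-methylphenyl)-4-methylhex-4-en-1-yl]-1,2-dimethylcyclopentyl]-4-methylpent-2-ene-1,4-diol | COc1c(C)cc(O)cc1C/C=C(\C)CC(O)C[C@@]1(C)CCC[C@@]1(C)C(O)/C=C/C(C)(C)O
F12 | step 23 | aryl acetate of F11 (acetate on the phenol oxygen) | COc1c(C)cc(OC(C)=O)cc1C/C=C(\C)CC(O)C[C@@]1(C)CCC[C@@]1(C)C(O)/C=C/C(C)(C)O
F13 | step 23 | aryl acetate of 38 | COc1c(C)cc(OC(C)=O)cc1C/C=C(\C)CC(=O)C[C@@]1(C)CCC[C@@]1(C)C(=O)/C=C/C(C)(C)O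
A1 | alternative 1 | bicyclo[3.3.0]oct-1(5)-en-2-one | O=C1CCC2=C1CCC2
A2 | alternative 1 | (1R,5R)-1,5-dimethylbicyclo[3.3.0]octan-2-one (cis-fused) | O=C1CC[C@@]2(C)CCC[C@@]12C
A3 | alternative 2 | 2-tert-butyl-6-methyl-1,3-dioxin-4-one (one enantiomer; the SMILES of A3 and A5 omit the configuration of the acetal centre) | CC1=CC(=O)OC(C(C)(C)C)O1
A4 | alternative 2 | 1,2-dimethylcyclopentene | CC1=C(C)CCC1
A5 | alternative 2 | cis-anti-cis tricyclic photoadduct (cyclobutane fused to dioxanone and cyclopentane) | C[C@@]12OC(C(C)(C)C)OC(=O)[C@@H]1[C@@]1(C)CCC[C@@]21C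
A6 | alternative 2 | methyl 2-[(1R,2R)-2-acetyl-1,2-dimethylcyclopentyl]acetate | COC(=O)C[C@@]1(C)CCC[C@@]1(C)C(C)=O
A7 | alternative 3 | bis-silyl ether terminal alkyne (S carbinol; CH2OTBS on the second quaternary carbon) | C#CC[C@H](O[Si](C)(C)C(C)(C)C)C[C@@]1(C)CCC[C@@]1(C)CO[Si](C)(C)C(C)(C)C
A8 | alternative 3 | fully protected E-alkene coupling product | COc1c(C)cc(O[Si](C(C)C)(C(C)C)C(C)C)cc1C/C=C(\C)C[C@H](O[Si](C)(C)C(C)(C)C)C[C@@]1(C)CCC[C@@]1(C)CO[Si](C)(C)C(C)(C)C
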